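**Strategy.** Both decalin halves come from one allyl decalin, which is joined to a central bis(α-methylidene) lactone–acrylate diester by two-fold cross-metathesis. Ring A of the decalin is annulated onto a preformed ring B. The feature exploited is ring A itself: the gem-dimethyl quaternary C4 and the three bare methylenes C1–C3 next to the quaternary C10. A monocyclic keto aldehyde acid (CHO on C10, C(CH3)2CO2H on C5) is decarboxylated by photoredox catalysis. The C4 radical adds to a vinylphosphonium salt (C3–C4 bond), and the ylide formed by radical–polar crossover closes ring A by Wittig reaction with the formyl carbon (C1=C2 bond), leaving only an alkene to hydrogenate.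

Key step: step 3

Remark: atom labels follow labdane numbering of each decalin unit (C4 = C(CH3)2, C10 = angular C–CH3, C9 = side-chain CH, C8 = methylidene carbon, C17 = its CH2).
Assumption: the sense of induction of the oxazaborolidinium catalyst on the α-methyl enone is taken to parallel that on cyclohex-2-enone; the (S)-proline-derived catalyst is written and its antipode would be used if the opposite sense were found.
Remark: keto aldehyde acid 6 may equilibrate with its cyclic lactol; its caesium carboxylate in step 3 is the open form.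

Step 1
Reactants: 1 2-methylcyclohex-2-en-1-one; 2 1-methoxy-2-methyl-1-(trimethylsilyloxy)prop-1-ene
Product: 4 methyl 2-[(1R,2R)-2-(dimethoxymethyl)-2-methyl-3-oxocyclohexyl]-2-methylpropanoate, via silyl enol ether 3 (not isolated)
Conditions: oxazaborolidinium salt from (S)-3,3-diphenyl-1-(2-methylphenyl)tetrahydro-1H,3H-pyrrolo[1,2-c][1,3,2]oxazaborole and HN(SO2CF3)2 (20 mol%), Ph3PO (25 mol%), toluene, −20 °C; then HC(OCH3)3, Me3SiOTf (10 mol%), CH2Cl2, −78 °C
Reagents that add atoms: trimethyl orthoformate, COC(OC)OC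
Why: Catalytic asymmetric Mukaiyama–Michael addition of the silyl ketene acetal should set C5 (R) under catalyst control and give the regiodefined tetrasubstituted silyl enol ether 3, which is then alkylated by the dimethoxycarbenium ion (Me3SiOTf-catalysed Mukaiyama-type reaction with an orthoester) on the face anti to the bulky C5 substituent, so that the quaternary C10 carries CH(OCH3)2 trans and CH3 cis to it.

Step 2
Reactants: 4 methyl 2-[(1R,2R)-2-(dimethoxymethyl)-2-methyl-3-oxocyclohexyl]-2-methylpropanoate
Product: 6 2-[(1R,2R)-2-formyl-2-methyl-3-oxocyclohexyl]-2-methylpropanoic acid, via keto acetal acid 5 (not isolated)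
Conditions: NaSEt, DMF, 90 °C; then 2 M HCl, THF, 40 °C
Reagents that add atoms: water, O
Why: SN2 demethylation by thiolate frees the hindered carboxyl group without acyl attack, and acid-catalysed acetal hydrolysis then unmasks the formyl group; no stereocenter is touched and the quaternary C10 cannot epimerise.

Step 3
Reactants: 6 2-[(1R,2R)-2-formyl-2-methyl-3-oxocyclohexyl]-2-methylpropanoic acid; 7 ethenyl(triphenyl)phosphonium bromide
Product: 9 (4aS,8aS)-5,5,8a-trimethyl-3,4,4a,5,6,8a-hexahydronaphthalen-1(2H)-one, via phosphonium ylide 8 (not isolated)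
Conditions: 2,4,5,6-tetra(9H-carbazol-9-yl)isophthalonitrile (2 mol%), Cs2CO3 (1.05 equiv), 7 (1.5 equiv), CH2Cl2, 450 nm LEDs, rt
Reagents that add atoms: none
Why: Photoredox radical–polar crossover annulation, the intramolecular form of the known three-component conjunctive olefination of a carboxylic acid, a vinylphosphonium salt and an aldehyde: the excited photocatalyst oxidises the caesium carboxylate of 6, loss of CO2 gives the tertiary C4 radical, this adds to the CH2 terminus of 7 (C3–C4 bond), and the α-phosphonio radical is reduced by the photocatalyst radical anion to ylide 8. The ylide carbon C2 then adds to the C1 formyl carbon on C10 in a 6-exo-trig mode and the oxaphosphetane collapses (Wittig reaction) to the cis C1=C2 alkene, which closes ring A. No stereocenter is created; the trans ring fusion is inherited from the trans arrangement of CHO on C10 and the C4 unit on C5 fixed in step 1, and C4 becomes the gem-dimethyl quaternary carbon. The step needs the ylide to choose the aldehyde over the C9 ketone, and this is secured by the substrate, because closure onto C9 would demand a bridgehead alkene in a bicyclo[3.3.1] frame (Bredt's rule). The nucleophilic tertiary radical and the strongly electrophilic vinylphosphonium ion are polarity-matched, which should favour Giese-type addition over radical oxidation.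

Step 4
Reactants: 9 (4aS,8aS)-5,5,8a-trimethyl-3,4,4a,5,6,8a-hexahydronaphthalen-1(2H)-one
Product: 10 (4aS,8aS)-5,5,8a-trimethyloctahydronaphthalen-1(2H)-one
Conditions: H2 (1 atm), palladium on carbon (Pd/C), EtOAc, rt
Reagents that add atoms: none
Why: Heterogeneous catalytic hydrogenation saturates the only C=C bond (cis-disubstituted C1=C2) and leaves the hindered ketone; no stereocenter is formed.

Step 5
Reactants: 10 (4aS,8aS)-5,5,8a-trimethyloctahydronaphthalen-1(2H)-one
Product: 12 (4aS,8aS)-5,5,8a-trimethyl-2-methylideneoctahydronaphthalen-1(2H)-one, via Mannich base 11 (not isolated)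
Conditions: (CH2O)n, N-methylanilinium trifluoroacetate, THF, reflux
Reagents that add atoms: formaldehyde (as paraformaldehyde), C=O
Why: Mannich-type α-methylenation can occur only at C8, the sole enolisable position because C10 is quaternary, and the Mannich base loses N-methylaniline to give the exocyclic enone (used at once to avoid dimerisation).

Step 6
Reactants: 12 (4aS,8aS)-5,5,8a-trimethyl-2-methylideneoctahydronaphthalen-1(2H)-one
Product: 14 methyl (1S,4aS,8aS)-5,5,8a-trimethyl-2-methylidene-1-(prop-2-en-1-yl)decahydronaphthalen-1-yl carbonate, via magnesium alkoxide 13 (not isolated)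
Conditions: CH2=CHCH2MgBr, THF, −78 °C; then ClCO2CH3, −78 °C to rt
Reagents that add atoms: allylmagnesium bromide, C=CC[Mg]Br; methyl chloroformate, COC(=O)Cl
Why: Grignard 1,2-addition of the allyl reagent to the enone carbonyl is expected mainly from the α face anti to the axial C10 methyl (this temporary C9 configuration is erased in step 7), and the tertiary alkoxide is trapped as the carbonate while low temperature and the magnesium counter-ion hold back anionic oxy-Cope rearrangement of the 1,5-dien-3-olate.

Step 7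
Reactants: 14 methyl (1S,4aS,8aS)-5,5,8a-trimethyl-2-methylidene-1-(prop-2-en-1-yl)decahydronaphthalen-1-yl carbonate
Product: 15 (1S,4aS,8aS)-5,5,8a-trimethyl-2-methylidene-1-(prop-2-en-1-yl)decahydronaphthalene
Conditions: Pd(OAc)2 (5 mol%), PBu3 (20 mol%), HCO2NH4, 1,4-dioxane, 60 °C
Reagents that add atoms: none
Why: Tsuji–Trost ionisation by zerovalent palladium gives the C9–C8–C17 π-allyl complex and formate hydrogenolysis delivers hydride to the more substituted terminus C9 from the palladium-bearing α face (anti to the angular methyl, reachable by η3–η1–η3 equilibration through the CH2 terminus), which keeps the exocyclic C8=CH2 bond and should set C9 (S) with the allyl group equatorial.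

Step 8
Reactants: 16 (4R)-4-hydroxyoxolan-2-one
Product: 19 (4R)-4-hydroxy-3-methylideneoxolan-2-one, via Mannich base 17 (not isolated), via ammonium iodide 18 (not isolated)
Conditions: LiN(iPr)2 (2.2 equiv), THF, −78 °C; [(CH3)2N=CH2]I, −78 to 0 °C; then CH3I, CH3OH, rt; then NaHCO3 (aq), CH2Cl2
Reagents that add atoms: Eschenmoser's salt, C=[N+](C)C.[I-]
Why: The alkoxide–enolate dianion (the alkoxide blocks β-elimination) undergoes Mannich aminomethylation trans to the alkoxide, and N-methylation followed by E1cB loss of trimethylamine gives the α-methylidene lactone; the carbinol stereocenter (R) comes unchanged from the chiral pool.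

Step 9
Reactants: 20 methyl 4,4-dimethoxybutanoate
Product: 23 methyl 4,4-dimethoxy-2-methylidenebutanoate, via Mannich base 21 (not isolated), via ammonium iodide 22 (not isolated)
Conditions: LiN(iPr)2, THF, −78 °C; [(CH3)2N=CH2]I; then CH3I, CH3OH, rt; then NaHCO3 (aq), CH2Cl2
Reagents that add atoms: Eschenmoser's salt, C=[N+](C)C.[I-]
Why: Ester enolate Mannich reaction, quaternisation and elimination of trimethylamine is the standard α-methylenation sequence; the γ-acetal is inert to base and no stereocenter is involved.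

Step 10
Reactants: 23 methyl 4,4-dimethoxy-2-methylidenebutanoate
Product: 24 4,4-dimethoxy-2-methylidenebutanoic acid
Conditions: LiOH, THF/H2O, 0 °C to rt; then 1 M HCl to pH 4, 0 °C
Reagents that add atoms: lithium hydroxide, [Li+].[OH-]
Why: Saponification of the unhindered acrylate ester; the acetal survives base and a brief cold acidification, and the acid is used directly.

Step 11
Reactants: 19 (4R)-4-hydroxy-3-methylideneoxolan-2-one; 24 4,4-dimethoxy-2-methylidenebutanoic acid
Product: 25 (3R)-4-methylidene-5-oxooxolan-3-yl 4,4-dimethoxy-2-methylidenebutanoate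
Conditions: DCC, DMAP (10 mol%), CH2Cl2, 0 °C
Reagents that add atoms: none
Why: Steglich esterification acylates the secondary allylic alcohol under near-neutral conditions; the C–O bond of the stereocenter is not broken, so (R) is retained.

Step 12
Reactants: 25 (3R)-4-methylidene-5-oxooxolan-3-yl 4,4-dimethoxy-2-methylidenebutanoate; 15 (1S,4aS,8aS)-5,5,8a-trimethyl-2-methylidene-1-(prop-2-en-1-yl)decahydronaphthalene (two molecules incorporated)
Product: 28 (3R,4E)-5-oxo-4-{2-[(1S,4aS,8aS)-5,5,8a-trimethyl-2-methylidenedecahydronaphthalen-1-yl]ethylidene}oxolan-3-yl (2E)-2-(2,2-dimethoxyethyl)-4-[(1S,4aS,8aS)-5,5,8a-trimethyl-2-methylidenedecahydronaphthalen-1-yl]but-2-enoate, via lactone-side mono-adduct 26 (not isolated), via acrylate-side mono-adduct 27 (not isolated)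
Conditions: second-generation Hoveyda–Grubbs catalyst [RuCl2(=CH-C6H4-2-OiPr)(1,3-dimesitylimidazolidin-2-ylidene)] (2 × 5 mol%), 2,6-dichloro-1,4-benzoquinone (20 mol%), 15 (5 equiv), CH2Cl2, 40 °C
Reagents that add atoms: none
Why: Two-fold olefin cross-metathesis joins the monosubstituted allyl alkene of 15 to each electron-poor 1,1-disubstituted alkene of 25 (a known pairing for α-methylene-γ-butyrolactones and α-substituted acrylates) with loss of ethene; the hindered exocyclic C8=CH2 groups should stay intact, both trisubstituted alkenes are expected as the thermodynamically favoured E isomers, and the benzoquinone suppresses ruthenium hydride alkene migration.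

Step 13
Reactants: 28 bis-decalin dimethyl acetal (full name in step 12)
Product: 29 (3R,4E)-5-oxo-4-{2-[(1S,4aS,8aS)-5,5,8a-trimethyl-2-methylidenedecahydronaphthalen-1-yl]ethylidene}oxolan-3-yl (2E)-2-(2-oxoethyl)-4-[(1S,4aS,8aS)-5,5,8a-trimethyl-2-methylidenedecahydronaphthalen-1-yl]but-2-enoate (CNP0274315.1)
Conditions: pyridinium p-toluenesulfonate (20 mol%), acetone/H2O, 45 °C
Reagents that add atoms: water, O
Why: Mild acid-catalysed acetal hydrolysis should unveil the aldehyde without isomerising the exocyclic alkenes or the β,γ-unsaturated aldehyde and without ionising the allylic ester; no stereocenter is affected.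

**Compound list**

1 | 2-methylcyclohex-2-en-1-one | CC1=CCCCC1=O | starting material
2 | 1-methoxy-2-methyl-1-(trimethylsilyloxy)prop-1-ene | COC(O[Si](C)(C)C)=C(C)C | starting material
3 | methyl 2-methyl-2-[(1R)-2-methyl-3-(trimethylsilyloxy)cyclohex-2-en-1-yl]propanoate (silyl enol ether, formed in the flask) | COC(=O)C(C)(C)[C@@H]1CCCC(O[Si](C)(C)C)=C1C | intermediate
4 | methyl 2-[(1R,2R)-2-(dimethoxymethyl)-2-methyl-3-oxocyclohexyl]-2-methylpropanoate | O=C1CCC[C@@H](C(C)(C)C(=O)OC)[C@]1(C)C(OC)OC | intermediate
5 | 2-[(1R,2R)-2-(dimethoxymethyl)-2-methyl-3-oxocyclohexyl]-2-methylpropanoic acid (formed in the flask) | O=C1CCC[C@@H](C(C)(C)C(=O)O)[C@]1(C)C(OC)OC | intermediate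
6 | 2-[(1R,2R)-2-formyl-2-methyl-3-oxocyclohexyl]-2-methylpropanoic acid | O=C1CCC[C@@H](C(C)(C)C(=O)O)[C@]1(C)C=O | intermediate
7 | ethenyl(triphenyl)phosphonium bromide | C=C[P+](c1ccccc1)(c1ccccc1)c1ccccc1.[Br-] | starting material
8 | (1R,6S)-1-methyl-6-[2-methyl-4-(triphenyl-λ5-phosphanylidene)butan-2-yl]-2-oxocyclohexane-1-carbaldehyde (ylide, formed in the flask) | O=C1CCC[C@@H](C(C)(C)CC=P(c2ccccc2)(c2ccccc2)c2ccccc2)[C@]1(C)C=O | intermediate
9 | (4aS,8aS)-5,5,8a-trimethyl-3,4,4a,5,6,8a-hexahydronaphthalen-1(2H)-one | O=C1CCC[C@H]2C(C)(C)CC=C[C@]12C | intermediate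
10 | (4aS,8aS)-5,5,8a-trimethyloctahydronaphthalen-1(2H)-one | O=C1CCC[C@H]2C(C)(C)CCC[C@]12C | intermediate
11 | (4aS,8aS)-5,5,8a-trimethyl-2-{[methyl(phenyl)amino]methyl}octahydronaphthalen-1(2H)-one (C2 epimers, formed in the flask) | O=C1C(CN(C)c3ccccc3)CC[C@H]2C(C)(C)CCC[C@]12C | intermediate
12 | (4aS,8aS)-5,5,8a-trimethyl-2-methylideneoctahydronaphthalen-1(2H)-one | O=C1C(=C)CC[C@H]2C(C)(C)CCC[C@]12C | intermediate
13 | bromomagnesium (1S,4aS,8aS)-5,5,8a-trimethyl-2-methylidene-1-(prop-2-en-1-yl)decahydronaphthalen-1-olate (formed in the flask) | C=CC[C@]1(O[Mg]Br)C(=C)CC[C@H]2C(C)(C)CCC[C@]12C | intermediate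
14 | methyl (1S,4aS,8aS)-5,5,8a-trimethyl-2-methylidene-1-(prop-2-en-1-yl)decahydronaphthalen-1-yl carbonate | COC(=O)O[C@@]1(CC=C)C(=C)CC[C@H]2C(C)(C)CCC[C@]12C | intermediate
15 | (1S,4aS,8aS)-5,5,8a-trimethyl-2-methylidene-1-(prop-2-en-1-yl)decahydronaphthalene | C=CC[C@H]1C(=C)CC[C@H]2C(C)(C)CCC[C@]12C | intermediate
16 | (4R)-4-hydroxyoxolan-2-one | O[C@H]1COC(=O)C1 | starting material
17 | (3R,4R)-3-[(dimethylamino)methyl]-4-hydroxyoxolan-2-one (formed in the flask) | O[C@H]1COC(=O)[C@@H]1CN(C)C | intermediate
18 | 1-[(3R,4R)-4-hydroxy-2-oxooxolan-3-yl]-N,N,N-trimethylmethanaminium iodide (formed in the flask) | O[C@H]1COC(=O)[C@@H]1C[N+](C)(C)C.[I-] | intermediate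
19 | (4R)-4-hydroxy-3-methylideneoxolan-2-one | O[C@H]1COC(=O)C1=C | intermediate
20 | methyl 4,4-dimethoxybutanoate | COC(=O)CCC(OC)OC | starting material
21 | methyl 2-[(dimethylamino)methyl]-4,4-dimethoxybutanoate (racemic, formed in the flask) | COC(=O)C(CN(C)C)CC(OC)OC | intermediate
22 | 2-(methoxycarbonyl)-4,4-dimethoxy-N,N,N-trimethylbutan-1-aminium iodide (racemic, formed in the flask) | COC(=O)C(C[N+](C)(C)C)CC(OC)OC.[I-] | intermediate
23 | methyl 4,4-dimethoxy-2-methylidenebutanoate | COC(=O)C(=C)CC(OC)OC | intermediate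
24 | 4,4-dimethoxy-2-methylidenebutanoic acid | OC(=O)C(=C)CC(OC)OC | intermediate
25 | (3R)-4-methylidene-5-oxooxolan-3-yl 4,4-dimethoxy-2-methylidenebutanoate | C=C(CC(OC)OC)C(=O)O[C@H]1COC(=O)C1=C | intermediate
26 | (3R,4E)-5-oxo-4-{2-[(1S,4aS,8aS)-5,5,8a-trimethyl-2-methylidenedecahydronaphthalen-1-yl]ethylidene}oxolan-3-yl 4,4-dimethoxy-2-methylidenebutanoate (formed in the flask) | C=C(CC(OC)OC)C(=O)O[C@H]1COC(=O)/C1=C/C[C@H]1C(=C)CC[C@H]2C(C)(C)CCC[C@]12C | intermediate
27 | (3R)-4-methylidene-5-oxooxolan-3-yl (2E)-2-(2,2-dimethoxyethyl)-4-[(1S,4aS,8aS)-5,5,8a-trimethyl-2-methylidenedecahydronaphthalen-1-yl]but-2-enoate (formed in the flask) | C=C1CC[C@H]2C(C)(C)CCC[C@]2(C)[C@H]1C/C=C(\CC(OC)OC)C(=O)O[C@H]1COC(=O)C1=C | intermediate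
28 | (3R,4E)-5-oxo-4-{2-[(1S,4aS,8aS)-5,5,8a-trimethyl-2-methylidenedecahydronaphthalen-1-yl]ethylidene}oxolan-3-yl (2E)-2-(2,2-dimethoxyethyl)-4-[(1S,4aS,8aS)-5,5,8a-trimethyl-2-methylidenedecahydronaphthalen-1-yl]but-2-enoate | C=C1CC[C@H]2C(C)(C)CCC[C@]2(C)[C@H]1C/C=C(\CC(OC)OC)C(=O)O[C@H]1COC(=O)/C1=C/C[C@H]1C(=C)CC[C@H]2C(C)(C)CCC[C@]12C | intermediate
29 | (3R,4E)-5-oxo-4-{2-[(1S,4aS,8aS)-5,5,8a-trimethyl-2-methylidenedecahydronaphthalen-1-yl]ethylidene}oxolan-3-yl (2E)-2-(2-oxoethyl)-4-[(1S,4aS,8aS)-5,5,8a-trimethyl-2-methylidenedecahydronaphthalen-1-yl]but-2-enoate | C=C1CC[C@H]2C(C)(C)CCC[C@]2(C)[C@H]1C/C=C(\CC=O)C(=O)O[C@H]1COC(=O)/C1=C/C[C@H]1C(=C)CC[C@H]2C(C)(C)CCC[C@]12C | target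

**Summary**

Total step count: 13. Longest linear sequence: 9 steps (steps 1–7, 12 and 13).

Steps most likely to fail:

Step 3 (key step). The cascade may stall after the radical addition: the ylide can be protonated before it finds the formyl group, the tertiary radical can be oxidised to an alkene, or the formyl group can be lost by retro-Claisen cleavage under the basic photochemical conditions. The fallback sets out from 6 and comes back at 9. The two bonds would be made by a decarboxylative Giese addition followed by a polar ring closure: photoredox addition of the acid to acrolein gives (1R,6S)-1-methyl-6-(2-methyl-5-oxopentan-2-yl)-2-oxocyclohexane-1-carbaldehyde F1. Pyrrolidinium acetate, added to the same flask, condenses the enolisable chain aldehyde onto the C10 formyl group (intramolecular aldol condensation) to the ring A enal (4aS,8aS)-4,4,8a-trimethyl-8-oxo-3,4,4a,5,6,7,8,8a-octahydronaphthalene-2-carbaldehyde F2. Rhodium-catalysed decarbonylation ([Rh(Ph2P(CH2)3PPh2)2]Cl, xylene, 140 °C) would then give 9, and the route continues with step 4.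

Step 1. Enantiofacial discrimination may be poor and turnover slow, because the α-methyl enone cannot bind the oxazaborolidinium ion in the two-point mode available to α-unsubstituted enones. The fallback sets out from 1 and 2 and comes back at 5. The addition would be run with an achiral Lewis acid (Me3SiOTf, CH2Cl2, −78 °C) to the racemic silyl enol ether F3, which is trapped with the orthoformate as before to the racemic keto acetal ester F4 and demethylated with NaSEt to the racemic keto acetal acid F5. Classical resolution by crystallisation of the 1-phenylethylammonium salt F6 (amine antipode to be chosen by screening) and acidification would return enantiopure 5, from which the acid hydrolysis of step 2 continues.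

Step 12. The second metathesis event at the more hindered 1,1-disubstituted alkene may remain incomplete while 15 is consumed by self-metathesis, and E/Z control may erode. The fallback sets out from 15, 19 and 23 and comes back at 28. Each acceptor would be used separately and in excess. Cross-metathesis of 15 with 19 gives the hydroxy lactone (3E,4R)-4-hydroxy-3-{2-[(1S,4aS,8aS)-5,5,8a-trimethyl-2-methylidenedecahydronaphthalen-1-yl]ethylidene}oxolan-2-one F7. Cross-metathesis of 15 with 23 gives methyl (2E)-2-(2,2-dimethoxyethyl)-4-[(1S,4aS,8aS)-5,5,8a-trimethyl-2-methylidenedecahydronaphthalen-1-yl]but-2-enoate F8, which LiOH saponifies to (2E)-2-(2,2-dimethoxyethyl)-4-[(1S,4aS,8aS)-5,5,8a-trimethyl-2-methylidenedecahydronaphthalen-1-yl]but-2-enoic acid F9. Steglich esterification (DCC, DMAP, 0 °C) of F7 with F9 would give 28, and the route continues with step 13.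

Further compounds
F1 | step 3 | (1R,6S)-1-methyl-6-(2-methyl-5-oxopentan-2-yl)-2-oxocyclohexane-1-carbaldehyde | O=C1CCC[C@@H](C(C)(C)CCC=O)[C@]1(C)C=O
F2 | step 3 | (4aS,8aS)-4,4,8a-trimethyl-8-oxo-3,4,4a,5,6,7,8,8a-octahydronaphthalene-2-carbaldehyde | O=C1CCC[C@H]2C(C)(C)CC(C=O)=C[C@]12C
F3 | step 1 | racemic methyl 2-methyl-2-[2-methyl-3-(trimethylsilyloxy)cyclohex-2-en-1-yl]propanoate | COC(=O)C(C)(C)C1CCCC(O[Si](C)(C)C)=C1C
F4 | step 1 | racemic methyl 2-[(1R*,2R*)-2-(dimethoxymethyl)-2-methyl-3-oxocyclohexyl]-2-methylpropanoate | COC(=O)C(C)(C)C1CCCC(=O)C1(C)C(OC)OC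
F5 | step 1 | racemic 2-[(1R*,2R*)-2-(dimethoxymethyl)-2-methyl-3-oxocyclohexyl]-2-methylpropanoic acid | OC(=O)C(C)(C)C1CCCC(=O)C1(C)C(OC)OC
F6 | step 1 | 1-phenylethylammonium 2-[(1R,2R)-2-(dimethoxymethyl)-2-methyl-3-oxocyclohexyl]-2-methylpropanoate (hand of the amine not drawn) | O=C1CCC[C@@H](C(C)(C)C(=O)[O-])[C@]1(C)C(OC)OC.CC([NH3+])c1ccccc1
F7 | step 12 | (3E,4R)-4-hydroxy-3-{2-[(1S,4aS,8aS)-5,5,8a-trimethyl-2-methylidenedecahydronaphthalen-1-yl]ethylidene}oxolan-2-one | O[C@H]1COC(=O)/C1=C/C[C@H]1C(=C)CC[C@H]2C(C)(C)CCC[C@]12C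
F8 | step 12 | methyl (2E)-2-(2,2-dimethoxyethyl)-4-[(1S,4aS,8aS)-5,5,8a-trimethyl-2-methylidenedecahydronaphthalen-1-yl]but-2-enoate | C=C1CC[C@H]2C(C)(C)CCC[C@]2(C)[C@H]1C/C=C(\CC(OC)OC)C(=O)OC
F9 | step 12 | (2E)-2-(2,2-dimethoxyethyl)-4-[(1S,4aS,8aS)-5,5,8a-trimethyl-2-methylidenedecahydronaphthalen-1-yl]but-2-enoic acid | C=C1CC[C@H]2C(C)(C)CCC[C@]2(C)[C@H]1C/C=C(\CC(OC)OC)C(=O)O
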